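## Retrosynthetic overview

1. The last C–C bond made is the benzylic CH2–CH= bond (C-1/C-2): benzylic chloride 30 and terminal alkyne 24 are joined in a one-pot Zr-catalysed syn-methylalumination / Ni-catalysed coupling, which also installs the C-3 methyl group and the E geometry; one double oxidation and one desilylation finish the synthesis.
2. Enabling feature: the ArCH2–CH=C(CH3)–CH2–C(=O) unit. C-2 carries one H, C-3 a methyl group, and the ketone carbon C-5 sits in the homopropargylic position, so with C-5 as a carbinol the alkene is the syn adduct of CH3 and benzyl across a terminal alkyne made by propargylation of an enal. Both ketone carbons (chain C-5 and ring C-3) travel as carbinols and are masked in the flask as aluminium alkoxides.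
3. Alkyne 24: the Z-enone geometry comes from syn-methylcupration of a 2-ynoate, followed by reduction, allylic oxidation and Barbier propargylation of the Z-enal.
4. The oxane is the only ring formed (the benzene ring is bought). Its O–C(CH3)2 bond is closed by Co-catalysed Markovnikov hydroalkoxylation of an isopropenyl carbinol; ring C-5 comes from an Ipc2BCl aldol with methacrolein and quaternary ring C-2 from Seebach alkylation of the (S)-lactic acid dioxolanone.
5. Arene 30: directed ortho-metalation of TIPS-protected 4-methoxy-3-methylphenol, formylation/reduction, chlorination.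

Key step: step 17

Remarks on the chemistry:
- Chain carbons are counted from the benzylic CH2 (C-1) to the CH2 on the ring (C-10); ring positions are oxane locants (O-1, quaternary C-2, C-3, C-4, carbinol C-5, C-6 with two methyls).
- The ring carbinol made in step 9 and the chain carbinol made in step 13 both become ketones in step 18; they are carried as epimer mixtures and written without configuration.
- 4-Methoxy-3-methylphenol and (5-iodopent-1-yn-1-yl)trimethylsilane are taken as commercial.

## Route

Step 1
Reactants: 1 (S)-lactic acid; 2 pivaldehyde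
Product: 3 (2S,5S)-2-tert-butyl-5-methyl-1,3-dioxolan-4-one
Conditions: cat. TsOH·H2O, cat. H2SO4, pentane, reflux (Dean–Stark); recrystallisation at −78 °C
Reagents that add atoms: none
Why: Acid-catalysed acetalisation of the α-hydroxy acid (Seebach dioxolanone formation) should give mainly the cis acetal, which relays the lactate configuration to the acetal carbon; no stereocentre of the target is formed here.

Step 2
Reactants: 3 (2S,5S)-2-tert-butyl-5-methyl-1,3-dioxolan-4-one; 4 (5-iodopent-1-yn-1-yl)trimethylsilane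
Product: 6 (2S,5R)-2-tert-butyl-5-methyl-5-[5-(trimethylsilyl)pent-4-yn-1-yl]-1,3-dioxolan-4-one, via lithium enolate 5 (not isolated)
Conditions: LDA, THF, −78 °C; then 4, THF–DMPU, −78 → −20 °C
Reagents that add atoms: none
Why: Enolate alkylation of a Seebach dioxolanone (self-regeneration of stereocentres) should occur anti to the tert-butyl group, setting the quaternary C–O centre (later ring C-2, R) with net retention of the lactate configuration.

Step 3
Reactants: 6 (2S,5R)-2-tert-butyl-5-methyl-5-[5-(trimethylsilyl)pent-4-yn-1-yl]-1,3-dioxolan-4-one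
Product: 7 (2R)-2-hydroxy-N-methoxy-N,2-dimethyl-7-(trimethylsilyl)hept-6-ynamide
Conditions: MeNH(OMe)·HCl, i-PrMgCl, THF, −20 → 0 °C
Reagents that add atoms: N,O-dimethylhydroxylamine hydrochloride (CNOC.Cl)
Why: Aminolysis of the activated acylal-type lactone by the magnesium amide (Weinreb amide formation) should open the dioxolanone and release pivaldehyde without touching the quaternary centre.

Step 4
Reactants: 7 (2R)-2-hydroxy-N-methoxy-N,2-dimethyl-7-(trimethylsilyl)hept-6-ynamide
Product: 8 (3R)-3-hydroxy-3-methyl-8-(trimethylsilyl)oct-7-yn-2-one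
Conditions: MeMgBr (3.5 equiv), THF, 0 °C → rt
Reagents that add atoms: methylmagnesium bromide (C[Mg]Br)
Why: Weinreb ketone synthesis: after deprotonation of the hydroxyl group the chelated tetrahedral intermediate should stop at the methyl ketone.

Step 5
Reactants: 8 (3R)-3-hydroxy-3-methyl-8-(trimethylsilyl)oct-7-yn-2-one
Product: 9 (3R)-3-methyl-8-(trimethylsilyl)-3-(trimethylsilyloxy)oct-7-yn-2-one
Conditions: N-(trimethylsilyl)imidazole, CH2Cl2, rt
Reagents that add atoms: N-(trimethylsilyl)imidazole (C[Si](C)(C)n1ccnc1)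
Why: O-silylation with a neutral silyl donor should mask the tertiary hydroxyl for the boron aldol reaction without enolising the ketone.

Step 6
Reactants: 9 (3R)-3-methyl-8-(trimethylsilyl)-3-(trimethylsilyloxy)oct-7-yn-2-one; 10 methacrolein
Product: 13 (3S,6R)-3,6-dihydroxy-2,6-dimethyl-11-(trimethylsilyl)undec-1-en-10-yn-5-one, via enol borinate 11 (not isolated), via O-TMS aldol 12 (not isolated)
Conditions: (+)-Ipc2BCl, Et3N, Et2O, 0 °C; 10, −78 → −20 °C; H2O2, MeOH, pH 7 buffer, 0 °C; citric acid, MeOH, rt
Reagents that add atoms: none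
Why: Paterson boron aldol reaction of a methyl ketone: the enol diisopinocampheylborinate (possible only on the methyl side) should add to the Si face of methacrolein under control of the (+)-Ipc ligands in a cyclic boron transition state, setting the carbinol centre (later ring C-5, S), while its epimer would be a separable diastereomer and the mild acid work-up removes the O-TMS group.

Step 7
Reactants: 13 (3S,6R)-3,6-dihydroxy-2,6-dimethyl-11-(trimethylsilyl)undec-1-en-10-yn-5-one
Product: 14 (3S,6R)-3-(tert-butyldimethylsilyloxy)-6-hydroxy-2,6-dimethyl-11-(trimethylsilyl)undec-1-en-10-yn-5-one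
Conditions: TBSCl, imidazole, DMF, 0 °C → rt
Reagents that add atoms: tert-butyldimethylsilyl chloride (CC(C)(C)[Si](C)(C)Cl)
Why: Silylation with TBSCl/imidazole should be selective for the secondary allylic hydroxyl because the tertiary α-keto hydroxyl is too hindered.

Step 8
Reactants: 14 (3S,6R)-3-(tert-butyldimethylsilyloxy)-6-hydroxy-2,6-dimethyl-11-(trimethylsilyl)undec-1-en-10-yn-5-one
Product: 15 (2R,5S)-5-(tert-butyldimethylsilyloxy)-2,6,6-trimethyl-2-[5-(trimethylsilyl)pent-4-yn-1-yl]oxan-3-one
Conditions: Co(salen) catalyst (5 mol %), N-fluoro-2,4,6-trimethylpyridinium tetrafluoroborate, PhSiH3, PhCF3, 0 °C → rt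
Reagents that add atoms: none
Why: Cobalt-hydride HAT-initiated radical–polar crossover hydroalkoxylation (Mukaiyama-type) should deliver H to the CH2 terminus of the isopropenyl group and let the tertiary hydroxyl capture the tertiary cation equivalent in a 6-exo mode, the Markovnikov regiochemistry allowing only the oxane and no new stereocentre arising because the new quaternary carbon carries two methyl groups.

Step 9
Reactants: 15 (2R,5S)-5-(tert-butyldimethylsilyloxy)-2,6,6-trimethyl-2-[5-(trimethylsilyl)pent-4-yn-1-yl]oxan-3-one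
Product: 17 (2R,5S)-5-(tert-butyldimethylsilyloxy)-2,6,6-trimethyl-2-(pent-4-yn-1-yl)oxan-3-ol (mixture of C-3 epimers), via TMS-alkyne alcohol 16 (not isolated)
Conditions: NaBH4, MeOH, 0 °C; then K2CO3, rt
Reagents that add atoms: none
Why: Borohydride reduction puts the ring carbonyl at the alcohol oxidation level required by the organolithium and organoaluminium steps (configuration irrelevant, re-oxidised in step 18), and base-mediated methanolysis cleaves the alkynyl C–Si bond.

Step 10
Reactants: 17 (2R,5S)-5-(tert-butyldimethylsilyloxy)-2,6,6-trimethyl-2-(pent-4-yn-1-yl)oxan-3-ol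
Product: 19 methyl 6-[(2R,5S)-5-(tert-butyldimethylsilyloxy)-3-(methoxycarbonyloxy)-2,6,6-trimethyloxan-2-yl]hex-2-ynoate, via dilithio species 18 (not isolated)
Conditions: n-BuLi (2.2 equiv), THF, −78 °C; ClCO2Me (3 equiv), −78 → 0 °C
Reagents that add atoms: methyl chloroformate (COC(=O)Cl)
Why: Acylation of the lithium acetylide gives the 2-ynoate while the lithium alkoxide is capped as a methyl carbonate that the later hydride step removes, and keeping the alkoxide at −78 °C should forestall 1,3-silyl migration.

Step 11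
Reactants: 19 methyl 6-[(2R,5S)-5-(tert-butyldimethylsilyloxy)-3-(methoxycarbonyloxy)-2,6,6-trimethyloxan-2-yl]hex-2-ynoate
Product: 20 methyl (2Z)-6-[(2R,5S)-5-(tert-butyldimethylsilyloxy)-3-(methoxycarbonyloxy)-2,6,6-trimethyloxan-2-yl]-3-methylhex-2-enoate
Conditions: Me2CuLi (from MeLi and CuI), THF, −78 °C; MeOH at −78 °C, then aq. NH4Cl
Reagents that add atoms: lithium dimethylcuprate ([Li+].C[Cu-]C)
Why: Syn-carbocupration of the 2-ynoate (Gilman conjugate addition) with cold protonation should place the new methyl group and the hydrogen cis, so the chain is cis to the ester and the Z geometry of the later enone is fixed.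

Step 12
Reactants: 20 methyl (2Z)-6-[(2R,5S)-5-(tert-butyldimethylsilyloxy)-3-(methoxycarbonyloxy)-2,6,6-trimethyloxan-2-yl]-3-methylhex-2-enoate
Product: 21 (2R,5S)-5-(tert-butyldimethylsilyloxy)-2-[(4Z)-6-hydroxy-4-methylhex-4-en-1-yl]-2,6,6-trimethyloxan-3-ol
Conditions: DIBAL-H (excess), CH2Cl2, −78 → 0 °C; Rochelle salt
Reagents that add atoms: none
Why: DIBAL-H should reduce the enoate 1,2 to the allylic alcohol and cleave the carbonate in the same operation without affecting the silyl ether or the alkene geometry.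

Step 13
Reactants: 21 (2R,5S)-5-(tert-butyldimethylsilyloxy)-2-[(4Z)-6-hydroxy-4-methylhex-4-en-1-yl]-2,6,6-trimethyloxan-3-ol; 22 propargyl bromide
Product: 24 (2R,5S)-5-(tert-butyldimethylsilyloxy)-2-[(4Z)-6-hydroxy-4-methylnon-4-en-8-yn-1-yl]-2,6,6-trimethyloxan-3-ol (mixture of carbinol epimers), via Z-enal 23 (not isolated)
Conditions: MnO2, CH2Cl2, rt; filtration; then Zn dust, 22, THF, 0 °C; aq. NH4Cl
Reagents that add atoms: none
Why: MnO2 oxidises only the allylic primary alcohol to the Z-enal, which is used at once to avoid Z/E isomerisation, and the zinc Barbier reaction (allenylzinc bromide, SE2′ 1,2-addition) should give the homopropargylic alcohol, whose uncontrolled carbinol centre becomes the C-5 ketone in step 18.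

Step 14
Reactants: 25 4-methoxy-3-methylphenol
Product: 26 (4-methoxy-3-methylphenoxy)triisopropylsilane
Conditions: TIPSCl, imidazole, DMF, rt
Reagents that add atoms: triisopropylsilyl chloride (CC(C)[Si](Cl)(C(C)C)C(C)C)
Why: Standard phenol silylation; the bulky TIPS ether neither directs nor permits lithiation next to it and survives the organometallic steps.

Step 15
Reactants: 26 (4-methoxy-3-methylphenoxy)triisopropylsilane
Product: 29 [2-methoxy-3-methyl-5-(triisopropylsilyloxy)phenyl]methanol, via aryllithium 27 (not isolated), via aldehyde 28 (not isolated)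
Conditions: n-BuLi, TMEDA, Et2O, 0 °C → rt; DMF, −78 → 0 °C; then MeOH, NaBH4, 0 °C
Reagents that add atoms: N,N-dimethylformamide (CN(C)C=O)
Why: Directed ortho-metalation: the methoxy group should direct lithiation to its only free ortho position (the other carries the methyl group and the positions next to OTIPS are shielded), and formylation followed by borohydride reduction in the same flask gives the benzylic alcohol.

Step 16
Reactants: 29 [2-methoxy-3-methyl-5-(triisopropylsilyloxy)phenyl]methanol
Product: 30 [3-(chloromethyl)-4-methoxy-5-methylphenoxy]triisopropylsilane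
Conditions: PPh3, N-chlorosuccinimide, CH2Cl2, −20 → 0 °C
Reagents that add atoms: N-chlorosuccinimide (O=C1CCC(=O)N1Cl)
Why: Appel-type chlorination under neutral conditions should convert the electron-rich benzylic alcohol into the chloride without cleaving the aryl silyl ether.

Step 17
Reactants: 24 (2R,5S)-5-(tert-butyldimethylsilyloxy)-2-[(4Z)-6-hydroxy-4-methylnon-4-en-8-yn-1-yl]-2,6,6-trimethyloxan-3-ol; 30 [3-(chloromethyl)-4-methoxy-5-methylphenoxy]triisopropylsilane
Product: 32 (2R,5S)-5-(tert-butyldimethylsilyloxy)-2-[(4Z,8E)-6-hydroxy-10-[2-methoxy-3-methyl-5-(triisopropylsilyloxy)phenyl]-4,8-dimethyldeca-4,8-dien-1-yl]-2,6,6-trimethyloxan-3-ol, via alkenylalane 31 (not isolated)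
Conditions: Me3Al (5 equiv), Cp2ZrCl2 (0.25 equiv), ClCH2CH2Cl, 0 °C → rt; concentration; THF, 30 (1.3 equiv), NiCl2(PPh3)2/n-BuLi (5 mol % Ni(0)), rt; aq. Rochelle salt
Reagents that add atoms: trimethylaluminium (C[Al](C)C)
Why: Cp2ZrCl2-catalysed syn-methylalumination of the terminal alkyne (the two hydroxyl groups are masked in the flask as dimethylaluminium alkoxides) places CH3 on the internal carbon and aluminium on the terminal carbon to give the (E)-2-methylalkenylalane 31; Ni(0) then inserts into the benzylic C–Cl bond of 30, the alkenyl group passes from Al to Ni, and reductive elimination forms the benzylic CH2–CH= bond with retention of the alkene geometry. The closest known reaction type is the Negishi carboalumination–cross-coupling of alkenylalanes with electron-rich benzylic chlorides, as used for ubiquinone side chains. No ring is closed and no stereocentre is formed; the step makes two C–C bonds (C-3–CH3 and C-1–C-2) and fixes the E geometry of the trisubstituted alkene through the syn-stereospecific addition. The selectivities needed are regioselectivity of the methylalumination (aluminium to the terminal carbon, normal for 1-alkynes), chemoselectivity for the alkyne over the trisubstituted Z-alkene (alkenes are inert under these conditions) and cross-coupling over homocoupling (chloride in slight excess, Ni(0)/PPh3). The silyl ethers and the ring ether should be inert to Me3Al at room temperature, and the aqueous work-up returns the two hydroxyl groups.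

Step 18
Reactants: 32 (2R,5S)-5-(tert-butyldimethylsilyloxy)-2-[(4Z,8E)-6-hydroxy-10-[2-methoxy-3-methyl-5-(triisopropylsilyloxy)phenyl]-4,8-dimethyldeca-4,8-dien-1-yl]-2,6,6-trimethyloxan-3-ol
Product: 33 (2R,5S)-5-(tert-butyldimethylsilyloxy)-2-[(4Z,8E)-10-[2-methoxy-3-methyl-5-(triisopropylsilyloxy)phenyl]-4,8-dimethyl-6-oxodeca-4,8-dien-1-yl]-2,6,6-trimethyloxan-3-one
Conditions: Dess–Martin periodinane, NaHCO3, CH2Cl2, 0 °C → rt
Reagents that add atoms: none
Why: Buffered Dess–Martin oxidation should convert both secondary carbinols (allylic chain carbinol and ring carbinol) into ketones in one operation without moving the β,γ-alkene into conjugation or isomerising the Z-enone.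

Step 19
Reactants: 33 (2R,5S)-5-(tert-butyldimethylsilyloxy)-2-[(4Z,8E)-10-[2-methoxy-3-methyl-5-(triisopropylsilyloxy)phenyl]-4,8-dimethyl-6-oxodeca-4,8-dien-1-yl]-2,6,6-trimethyloxan-3-one
Product: 34 (2R,5S)-5-hydroxy-2-[(4Z,8E)-10-(5-hydroxy-2-methoxy-3-methylphenyl)-4,8-dimethyl-6-oxodeca-4,8-dien-1-yl]-2,6,6-trimethyloxan-3-one (CNP0268050.1)
Conditions: HF·pyridine, pyridine, THF, 0 °C → rt
Reagents that add atoms: none
Why: Buffered fluoride desilylation should cleave the aryl TIPS ether and the secondary TBS ether under conditions neither basic enough for β-elimination or retro-aldol of the β-hydroxy ketone nor acidic enough to isomerise the skipped dienone.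

## Compound list

1 | (S)-lactic acid | C[C@H](O)C(=O)O | starting material
2 | pivaldehyde | CC(C)(C)C=O | starting material
3 | (2S,5S)-2-tert-butyl-5-methyl-1,3-dioxolan-4-one | C[C@@H]1O[C@H](C(C)(C)C)OC1=O | intermediate
4 | (5-iodopent-1-yn-1-yl)trimethylsilane | C[Si](C)(C)C#CCCCI | starting material
5 | lithium enolate of 3 | CC1=C(O[Li])O[C@@H](C(C)(C)C)O1 | intermediate (not isolated)
6 | (2S,5R)-2-tert-butyl-5-methyl-5-[5-(trimethylsilyl)pent-4-yn-1-yl]-1,3-dioxolan-4-one | C[C@]1(CCCC#C[Si](C)(C)C)O[C@H](C(C)(C)C)OC1=O | intermediate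
7 | (2R)-2-hydroxy-N-methoxy-N,2-dimethyl-7-(trimethylsilyl)hept-6-ynamide | CON(C)C(=O)[C@](C)(O)CCCC#C[Si](C)(C)C | intermediate
8 | (3R)-3-hydroxy-3-methyl-8-(trimethylsilyl)oct-7-yn-2-one | CC(=O)[C@](C)(O)CCCC#C[Si](C)(C)C | intermediate
9 | (3R)-3-methyl-8-(trimethylsilyl)-3-(trimethylsilyloxy)oct-7-yn-2-one | CC(=O)[C@](C)(O[Si](C)(C)C)CCCC#C[Si](C)(C)C | intermediate
10 | methacrolein | CC(=C)C=O | starting material
11 | enol di[(+)-isopinocampheyl]borinate of 9 | C=C(OB([C@H]1C[C@H]2C[C@@H]([C@@H]1C)C2(C)C)[C@H]1C[C@H]2C[C@@H]([C@@H]1C)C2(C)C)[C@](C)(O[Si](C)(C)C)CCCC#C[Si](C)(C)C | intermediate (not isolated)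
12 | (3S,6R)-3-hydroxy-2,6-dimethyl-11-(trimethylsilyl)-6-(trimethylsilyloxy)undec-1-en-10-yn-5-one | C=C(C)[C@@H](O)CC(=O)[C@](C)(O[Si](C)(C)C)CCCC#C[Si](C)(C)C | intermediate (not isolated)
13 | (3S,6R)-3,6-dihydroxy-2,6-dimethyl-11-(trimethylsilyl)undec-1-en-10-yn-5-one | C=C(C)[C@@H](O)CC(=O)[C@](C)(O)CCCC#C[Si](C)(C)C | intermediate
14 | (3S,6R)-3-(tert-butyldimethylsilyloxy)-6-hydroxy-2,6-dimethyl-11-(trimethylsilyl)undec-1-en-10-yn-5-one | C=C(C)[C@@H](O[Si](C)(C)C(C)(C)C)CC(=O)[C@](C)(O)CCCC#C[Si](C)(C)C | intermediate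
15 | (2R,5S)-5-(tert-butyldimethylsilyloxy)-2,6,6-trimethyl-2-[5-(trimethylsilyl)pent-4-yn-1-yl]oxan-3-one | C[Si](C)(C)C#CCCC[C@@]1(C)OC(C)(C)[C@@H](O[Si](C)(C)C(C)(C)C)CC1=O | intermediate
16 | (2R,5S)-5-(tert-butyldimethylsilyloxy)-2,6,6-trimethyl-2-[5-(trimethylsilyl)pent-4-yn-1-yl]oxan-3-ol (C-3 epimers) | C[Si](C)(C)C#CCCC[C@@]1(C)OC(C)(C)[C@@H](O[Si](C)(C)C(C)(C)C)CC1O | intermediate (not isolated)
17 | (2R,5S)-5-(tert-butyldimethylsilyloxy)-2,6,6-trimethyl-2-(pent-4-yn-1-yl)oxan-3-ol (C-3 epimers) | C#CCCC[C@@]1(C)OC(C)(C)[C@@H](O[Si](C)(C)C(C)(C)C)CC1O | intermediate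
18 | dilithio species of 17 (lithium alkoxide and lithium acetylide) | [Li]C#CCCC[C@@]1(C)OC(C)(C)[C@@H](O[Si](C)(C)C(C)(C)C)CC1O[Li] | intermediate (not isolated)
19 | methyl 6-[(2R,5S)-5-(tert-butyldimethylsilyloxy)-3-(methoxycarbonyloxy)-2,6,6-trimethyloxan-2-yl]hex-2-ynoate | COC(=O)C#CCCC[C@@]1(C)OC(C)(C)[C@@H](O[Si](C)(C)C(C)(C)C)CC1OC(=O)OC | intermediate
20 | methyl (2Z)-6-[(2R,5S)-5-(tert-butyldimethylsilyloxy)-3-(methoxycarbonyloxy)-2,6,6-trimethyloxan-2-yl]-3-methylhex-2-enoate | COC(=O)/C=C(/C)CCC[C@@]1(C)OC(C)(C)[C@@H](O[Si](C)(C)C(C)(C)C)CC1OC(=O)OC | intermediate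
21 | (2R,5S)-5-(tert-butyldimethylsilyloxy)-2-[(4Z)-6-hydroxy-4-methylhex-4-en-1-yl]-2,6,6-trimethyloxan-3-ol | OC/C=C(/C)CCC[C@@]1(C)OC(C)(C)[C@@H](O[Si](C)(C)C(C)(C)C)CC1O | intermediate
22 | propargyl bromide | C#CCBr | starting material
23 | (2Z)-6-[(2R,5S)-5-(tert-butyldimethylsilyloxy)-3-hydroxy-2,6,6-trimethyloxan-2-yl]-3-methylhex-2-enal | O=C/C=C(/C)CCC[C@@]1(C)OC(C)(C)[C@@H](O[Si](C)(C)C(C)(C)C)CC1O | intermediate (not isolated)
24 | (2R,5S)-5-(tert-butyldimethylsilyloxy)-2-[(4Z)-6-hydroxy-4-methylnon-4-en-8-yn-1-yl]-2,6,6-trimethyloxan-3-ol (carbinol epimers) | C#CCC(O)/C=C(/C)CCC[C@@]1(C)OC(C)(C)[C@@H](O[Si](C)(C)C(C)(C)C)CC1O | intermediate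
25 | 4-methoxy-3-methylphenol | COc1ccc(O)cc1C | starting material
26 | (4-methoxy-3-methylphenoxy)triisopropylsilane | COc1ccc(O[Si](C(C)C)(C(C)C)C(C)C)cc1C | intermediate
27 | [2-methoxy-3-methyl-5-(triisopropylsilyloxy)phenyl]lithium | COc1c([Li])cc(O[Si](C(C)C)(C(C)C)C(C)C)cc1C | intermediate (not isolated)
28 | 2-methoxy-3-methyl-5-(triisopropylsilyloxy)benzaldehyde | COc1c(C)cc(O[Si](C(C)C)(C(C)C)C(C)C)cc1C=O | intermediate (not isolated)
29 | [2-methoxy-3-methyl-5-(triisopropylsilyloxy)phenyl]methanol | COc1c(C)cc(O[Si](C(C)C)(C(C)C)C(C)C)cc1CO | intermediate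
30 | [3-(chloromethyl)-4-methoxy-5-methylphenoxy]triisopropylsilane | COc1c(C)cc(O[Si](C(C)C)(C(C)C)C(C)C)cc1CCl | intermediate
31 | (E)-alkenyldimethylalane of 24 with both hydroxyls as dimethylaluminium alkoxides | C[Al](C)/C=C(\C)CC(O[Al](C)C)/C=C(/C)CCC[C@@]1(C)OC(C)(C)[C@@H](O[Si](C)(C)C(C)(C)C)CC1O[Al](C)C | intermediate (not isolated)
32 | (2R,5S)-5-(tert-butyldimethylsilyloxy)-2-[(4Z,8E)-6-hydroxy-10-[2-methoxy-3-methyl-5-(triisopropylsilyloxy)phenyl]-4,8-dimethyldeca-4,8-dien-1-yl]-2,6,6-trimethyloxan-3-ol (carbinol epimers) | COc1c(C)cc(O[Si](C(C)C)(C(C)C)C(C)C)cc1C/C=C(\C)CC(O)/C=C(/C)CCC[C@@]1(C)OC(C)(C)[C@@H](O[Si](C)(C)C(C)(C)C)CC1O | intermediate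
33 | (2R,5S)-5-(tert-butyldimethylsilyloxy)-2-[(4Z,8E)-10-[2-methoxy-3-methyl-5-(triisopropylsilyloxy)phenyl]-4,8-dimethyl-6-oxodeca-4,8-dien-1-yl]-2,6,6-trimethyloxan-3-one | COc1c(C)cc(O[Si](C(C)C)(C(C)C)C(C)C)cc1C/C=C(\C)CC(=O)/C=C(/C)CCC[C@@]1(C)OC(C)(C)[C@@H](O[Si](C)(C)C(C)(C)C)CC1=O | intermediate
34 | (2R,5S)-5-hydroxy-2-[(4Z,8E)-10-(5-hydroxy-2-methoxy-3-methylphenyl)-4,8-dimethyl-6-oxodeca-4,8-dien-1-yl]-2,6,6-trimethyloxan-3-one (CNP0268050.1) | COc1c(C)cc(O)cc1C/C=C(\C)CC(=O)/C=C(/C)CCC[C@@]1(C)OC(C)(C)[C@@H](O)CC1=O | target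

## Step count and risks

Total step count: 19. Longest linear sequence: 16 steps (steps 1–13 and 17–19); the arene branch (steps 14–16) has 3 steps.

Steps most likely to fail:

1. Step 17 (key step). The alkoxide-chelated alkenylalane may transmetalate to nickel only slowly, so that protodealumination, methyl transfer from aluminium to the benzylic chloride, or homocoupling of the chloride take over. The fallback sets out from 24 and 30 and comes back at 32. Alkyne 24 is put through the same Zr-catalysed methylalumination, but the alane is quenched with iodine to give the (E)-vinyl iodide F1, the standard outcome for homopropargylic alcohols. Separately, zinc dust and LiCl in THF convert 30 into the benzylic zinc chloride F2. A Pd-catalysed Negishi coupling of F1 with F2 (Pd(OAc)2/SPhos, THF, rt, free hydroxyl groups tolerated) should then give 32. This reverses the polarity of the two partners and separates the carbometalation from the C–C coupling.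

2. Step 8. Instead of capture by the hindered tertiary hydroxyl, the tertiary radical may be reduced (net hydrogenation of the isopropenyl group) or may give back a hydrogen atom from the neighbouring carbinol carbon (isomerisation to a silyl enol ether). The fallback sets out from 14 and comes back at 15. Iodoetherification (NIS, NaHCO3, MeCN, 0 °C) should close the same ring in the 6-exo Markovnikov sense to the iodomethyl oxanone F3; either configuration at the new C(CH3)(CH2I) carbon is acceptable. Radical deiodination (Bu3SnH, Et3B/air, toluene, rt) then turns CH2I into the second methyl group and gives 15.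

3. Step 6. Facial selectivity at the new carbinol may be poor if reagent control by the Ipc ligands is opposed by the α-silyloxy quaternary centre, and enolisation of the hindered ketone may be slow; the sense of induction would be checked by Mosher ester analysis of 13. The fallback sets out from 9 and comes back at 13. TMSOTf/Et3N converts 9 into the trimethylsilyl enol ether F4, which is added to 10 in a catalytic enantioselective Mukaiyama aldol reaction (tartaric-acid-derived chiral (acyloxy)borane Lewis acid, EtCN, −78 °C, open transition state, catalyst enantiomer chosen for Si-face attack). Acidic work-up (citric acid, MeOH) cleaves both O–TMS groups and gives 13. In either variant the unwanted C-3 epimer of 13 is a diastereomer and can be removed by chromatography.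

Further compounds
F1 | step 17 | (2R,5S)-5-(tert-butyldimethylsilyloxy)-2-[(4Z,8E)-6-hydroxy-9-iodo-4,8-dimethylnona-4,8-dien-1-yl]-2,6,6-trimethyloxan-3-ol | I/C=C(\C)CC(O)/C=C(/C)CCC[C@@]1(C)OC(C)(C)[C@@H](O[Si](C)(C)C(C)(C)C)CC1O
F2 | step 17 | [2-methoxy-3-methyl-5-(triisopropylsilyloxy)benzyl]zinc chloride | COc1c(C)cc(O[Si](C(C)C)(C(C)C)C(C)C)cc1C[Zn]Cl
F3 | step 8 | (2R,5S)-5-(tert-butyldimethylsilyloxy)-6-(iodomethyl)-2,6-dimethyl-2-[5-(trimethylsilyl)pent-4-yn-1-yl]oxan-3-one (C-6 epimers) | C[Si](C)(C)C#CCCC[C@@]1(C)OC(C)(CI)[C@@H](O[Si](C)(C)C(C)(C)C)CC1=O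
F4 | step 6 | (3R)-3-methyl-8-(trimethylsilyl)-2,3-bis(trimethylsilyloxy)oct-1-en-7-yne | C=C(O[Si](C)(C)C)[C@](C)(O[Si](C)(C)C)CCCC#C[Si](C)(C)C
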